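**Retrosynthetic overview**
- The lactone (the only ring of the target, closed last) is opened to a (Z)-5-hydroxy-2-enoate; its C2=C3 bond comes from a Z-selective olefination of a C3 aldehyde.
- The all-syn diol pairs are masked as 2,4,6-cis-1,3-dioxanes: ring A (O9/O11) is formed first, ring B (O5/O7) second, the lactone third.
- Key disconnections are the C9–O and C5–O bonds, each made by an acetaldehyde-hemiacetal-tethered oxa-conjugate addition onto a δ-hydroxy enal that is generated in the same flask by cross-metathesis with crotonaldehyde.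
- The anchoring carbinols C11 and C7 come from a catalytic enantioselective allylation of cetyl alcohol and a reagent-controlled allylboration of the ring-A aldehyde.
- Building blocks: hexadecan-1-ol, allyl acetate, crotonaldehyde, acetaldehyde, an allylborane and a phosphonoacetate.

Assumption: positions C1–C26 use the open-chain numbering of the target (C1 lactone carbonyl, C5 ring CH–O, C7, C9, C11 carbinols), and the (S)-bisphosphine of step 1 and the (−)-allylborane of step 3 are taken to give the configurations drawn; should either induce the opposite sense, its enantiomer is used.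

**Route**

Step 1
Reactants: 1 hexadecan-1-ol; 2 allyl acetate
Product: 4 (4R)-nonadec-1-en-4-ol, via hexadecanal 3 (not isolated)
Conditions: [Ir(cod)Cl]2 (2.5 mol%), (S)-Cl,MeO-BIPHEP (5 mol%), Cs2CO3 (20 mol%), 4-chloro-3-nitrobenzoic acid (10 mol%), 2 (2 equiv), THF, 100 °C, sealed tube
Reagents that add atoms: allyl acetate, C=CCOC(C)=O
Why: Krische-type iridium-catalysed transfer-hydrogenative carbonyl allylation, in which the alcohol is dehydrogenated to 3 and the cyclometallated π-allyl iridium complex adds to it through a closed chair transition state whose face is fixed by the (S)-bisphosphine, setting C11 as R.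

Step 2
Reactants: 4 (4R)-nonadec-1-en-4-ol; 5 (E)-but-2-enal; 6 acetaldehyde
Product: 9 2-[(2R,4R,6R)-2-methyl-6-pentadecyl-1,3-dioxan-4-yl]acetaldehyde, via hydroxy enal 7 (not isolated), via hemiacetal 8 (not isolated)
Conditions: 5 (3 equiv), second-generation Hoveyda–Grubbs catalyst RuCl2(SIMes)(=CH-C6H4-2-OiPr) (3 mol%), CH2Cl2, 40 °C until 4 is consumed; strip volatiles; then 6 (10 equiv), Bi(NO3)3·5H2O (10 mol%), CH2Cl2, 23 °C, same flask
Reagents that add atoms: (E)-but-2-enal, C/C=C/C=O; acetaldehyde, CC=O
Why: Proposed new method: a one-flask ruthenium/bismuth relay not yet shown for this three-component case, in which E-selective cross-metathesis of 4 with 5 (propene is lost) gives δ-hydroxy enal 7 and trivalent bismuth nitrate then promotes reversible hemiacetal formation with 6 (8) and 6-exo-trig oxa-conjugate addition of the hemiacetal oxygen to C9; because both events are reversible the system funnels to the all-equatorial 2,4,6-cis-1,3-dioxane, so the new C9–O bond is set syn to C11 and the acetal carbon cis as well; closest known reactions are the domino cross-metathesis/intramolecular oxa-Michael cyclisation of hydroxy alkenes to tetrahydropyrans and the bismuth-mediated two-component hemiacetal/oxa-conjugate addition of isolated δ-hydroxy enals.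

Step 3
Reactants: 9 2-[(2R,4R,6R)-2-methyl-6-pentadecyl-1,3-dioxan-4-yl]acetaldehyde; 10 (−)-B-allyldiisopinocampheylborane
Product: 12 (2S)-1-[(2R,4S,6R)-2-methyl-6-pentadecyl-1,3-dioxan-4-yl]pent-4-en-2-ol, via borinate 11 (not isolated)
Conditions: 10 (1.3 equiv, 1 M in pentane), Et2O, −78 °C; then NaOH (3 M aq), H2O2 (30% aq), 0 to 23 °C
Reagents that add atoms: (−)-B-allyldiisopinocampheylborane, C=CCB([C@H]1[C@H](C)[C@H]2C[C@@H](C1)C2(C)C)[C@H]1[C@H](C)[C@H]2C[C@@H](C1)C2(C)C
Why: Brown allylboration, whose chair Zimmerman–Traxler transition state is dominated by the isopinocampheyl groups (reagent control, Si-face attack), overriding the weak 1,3-induction of the β-acetal oxygen and setting C7 syn to C9 before alkaline peroxide cleaves borinate 11.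

Step 4
Reactants: 12 (2S)-1-[(2R,4S,6R)-2-methyl-6-pentadecyl-1,3-dioxan-4-yl]pent-4-en-2-ol; 5 (E)-but-2-enal; 6 acetaldehyde
Product: 15 2-[(2R,4R,6R)-2-methyl-6-{[(2R,4R,6R)-2-methyl-6-pentadecyl-1,3-dioxan-4-yl]methyl}-1,3-dioxan-4-yl]acetaldehyde, via hydroxy enal 13 (not isolated), via hemiacetal 14 (not isolated)
Conditions: 5 (3 equiv), second-generation Hoveyda–Grubbs catalyst RuCl2(SIMes)(=CH-C6H4-2-OiPr) (3 mol%), CH2Cl2, 40 °C; strip volatiles; then 6 (10 equiv), Bi(NO3)3·5H2O (10 mol%), CH2Cl2, 23 °C, same flask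
Reagents that add atoms: (E)-but-2-enal, C/C=C/C=O; acetaldehyde, CC=O
Why: Proposed new method: the same ruthenium/bismuth relay as in step 2 on a substrate that already carries ring A, in which cross-metathesis gives enal 13 and hemiacetal 14 closes by oxa-conjugate addition onto C5 under thermodynamic control to the all-cis ring B, so the C5–O bond is set syn to C7, while acetal exchange of ring A with excess 6 is degenerate; closest known reactions are those named for step 2.

Step 5
Reactants: 15 2-[(2R,4R,6R)-2-methyl-6-{[(2R,4R,6R)-2-methyl-6-pentadecyl-1,3-dioxan-4-yl]methyl}-1,3-dioxan-4-yl]acetaldehyde; 16 methyl bis(2,2,2-trifluoroethyl)phosphonoacetate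
Product: 17 methyl (2Z)-4-[(2S,4S,6S)-2-methyl-6-{[(2R,4R,6R)-2-methyl-6-pentadecyl-1,3-dioxan-4-yl]methyl}-1,3-dioxan-4-yl]but-2-enoate
Conditions: 16 (1.3 equiv), KN(SiMe3)2 (1.25 equiv), 18-crown-6 (3 equiv), THF, −78 °C
Reagents that add atoms: methyl bis(2,2,2-trifluoroethyl)phosphonoacetate, COC(=O)CP(=O)(OCC(F)(F)F)OCC(F)(F)F
Why: Still–Gennari variant of the Horner–Wadsworth–Emmons olefination, in which the electron-poor phosphonate with a crown-separated potassium ion collapses irreversibly from the kinetic syn adduct to give the (Z)-enoate needed for ring closure, with no stereocentre touched at −78 °C.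

Step 6
Reactants: 17 methyl (2Z)-4-[(2S,4S,6S)-2-methyl-6-{[(2R,4R,6R)-2-methyl-6-pentadecyl-1,3-dioxan-4-yl]methyl}-1,3-dioxan-4-yl]but-2-enoate
Product: 19 (6S)-6-[(2R,4R,6R)-2,4,6-trihydroxyhenicosyl]-5,6-dihydro-2H-pyran-2-one, via seco ester 18 (not isolated)
Conditions: AcOH/H2O/THF (4:1:1), 55 °C, N2 sweep; then toluene azeotrope
Reagents that add atoms: none
Why: Acid-catalysed acetal hydrolysis (acetaldehyde is swept out) frees the four hydroxyls of 18, and the C5 hydroxyl then lactonises onto the (Z)-ester by acyl substitution to close the lactone, the last ring formed, without touching any stereocentre.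

**Compound list**
1 | hexadecan-1-ol (cetyl alcohol) | CCCCCCCCCCCCCCCCO | starting material
2 | allyl acetate | CC(=O)OCC=C | starting material
3 | hexadecanal | CCCCCCCCCCCCCCCC=O | intermediate
4 | (4R)-nonadec-1-en-4-ol | CCCCCCCCCCCCCCC[C@@H](O)CC=C | intermediate
5 | (E)-but-2-enal (crotonaldehyde) | C/C=C/C=O | starting material
6 | acetaldehyde | CC=O | starting material
7 | (2E,5R)-5-hydroxyicos-2-enal | CCCCCCCCCCCCCCC[C@@H](O)C/C=C/C=O | intermediate
8 | (2E,5R)-5-(1-hydroxyethoxy)icos-2-enal (acetaldehyde hemiacetal of 7, hemiacetal carbon undefined) | CCCCCCCCCCCCCCC[C@@H](OC(C)O)C/C=C/C=O | intermediate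
9 | 2-[(2R,4R,6R)-2-methyl-6-pentadecyl-1,3-dioxan-4-yl]acetaldehyde (all-cis ring A) | CCCCCCCCCCCCCCC[C@@H]1C[C@H](CC=O)O[C@H](C)O1 | intermediate
10 | (−)-B-allyldiisopinocampheylborane (Ipc groups with the configuration of (−)-isopinocampheol) | C=CCB([C@H]1[C@H](C)[C@H]2C[C@@H](C1)C2(C)C)[C@H]1[C@H](C)[C@H]2C[C@@H](C1)C2(C)C | starting material
11 | diisopinocampheylborinate ester of 12 (B–O at the C7 oxygen, Ipc groups as in 10) | CCCCCCCCCCCCCCC[C@@H]1C[C@H](C[C@@H](OB([C@H]2[C@H](C)[C@H]3C[C@@H](C2)C3(C)C)[C@H]2[C@H](C)[C@H]3C[C@@H](C2)C3(C)C)CC=C)O[C@H](C)O1 | intermediate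
12 | (2S)-1-[(2R,4S,6R)-2-methyl-6-pentadecyl-1,3-dioxan-4-yl]pent-4-en-2-ol | CCCCCCCCCCCCCCC[C@@H]1C[C@H](C[C@@H](O)CC=C)O[C@H](C)O1 | intermediate
13 | (2E,5S)-5-hydroxy-6-[(2R,4S,6R)-2-methyl-6-pentadecyl-1,3-dioxan-4-yl]hex-2-enal | CCCCCCCCCCCCCCC[C@@H]1C[C@H](C[C@@H](O)C/C=C/C=O)O[C@H](C)O1 | intermediate
14 | acetaldehyde hemiacetal of 13 (1-hydroxyethyl ether at the C7 oxygen, hemiacetal carbon undefined) | CCCCCCCCCCCCCCC[C@@H]1C[C@H](C[C@@H](OC(C)O)C/C=C/C=O)O[C@H](C)O1 | intermediate
15 | 2-[(2R,4R,6R)-2-methyl-6-{[(2R,4R,6R)-2-methyl-6-pentadecyl-1,3-dioxan-4-yl]methyl}-1,3-dioxan-4-yl]acetaldehyde (rings A and B both all-cis) | CCCCCCCCCCCCCCC[C@@H]1C[C@H](C[C@@H]2C[C@H](CC=O)O[C@H](C)O2)O[C@H](C)O1 | intermediate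
16 | methyl bis(2,2,2-trifluoroethyl)phosphonoacetate | COC(=O)CP(=O)(OCC(F)(F)F)OCC(F)(F)F | starting material
17 | methyl (2Z)-4-[(2S,4S,6S)-2-methyl-6-{[(2R,4R,6R)-2-methyl-6-pentadecyl-1,3-dioxan-4-yl]methyl}-1,3-dioxan-4-yl]but-2-enoate | CCCCCCCCCCCCCCC[C@@H]1C[C@H](C[C@@H]2C[C@H](C/C=C\C(=O)OC)O[C@H](C)O2)O[C@H](C)O1 | intermediate
18 | methyl (2Z,5S,7S,9R,11R)-5,7,9,11-tetrahydroxyhexacos-2-enoate (seco ester) | CCCCCCCCCCCCCCC[C@@H](O)C[C@@H](O)C[C@@H](O)C[C@@H](O)C/C=C\C(=O)OC | intermediate
19 | (6S)-6-[(2R,4R,6R)-2,4,6-trihydroxyhenicosyl]-5,6-dihydro-2H-pyran-2-one | CCCCCCCCCCCCCCC[C@@H](O)C[C@@H](O)C[C@@H](O)C[C@@H]1CC=CC(=O)O1 | target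

**Step count and risks**

Total step count: 6. Longest linear sequence: 6 (the route is fully linear from 1).

Steps most likely to fail:

Step 2 (the proposed new relay). Ruthenium residues, leftover 5 acting as a competing tether aldehyde, or unconverted 4 undergoing Prins cyclisation with 6 could spoil the bismuth stage. The fallback uses known chemistry as two separate reactions: starting from 4, the cross-metathesis with 5 is run alone, hydroxy enal 7 is isolated and purified, and pure 7 is then submitted to the established bismuth nitrate-mediated two-component hemiacetal/oxa-conjugate addition with 6, which returns to the route at 9. This fallback makes no compound outside the list (none F0).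

Step 3. The desired 1,3-syn addition opposes the intrinsic bias of a β-alkoxy aldehyde, so the diastereomer ratio may erode, and 9 can open by retro-oxa-Michael on handling. The fallback changes oxidation level and catalyst type: starting from 9, NaBH4 in MeOH at 0 °C gives the primary alcohol 2-[(2R,4S,6R)-2-methyl-6-pentadecyl-1,3-dioxan-4-yl]ethan-1-ol F1. F1 is then allylated with 2 under the iridium transfer-hydrogenation conditions of step 1 (same (S)-ligand, catalyst-controlled, aldehyde present only transiently), which returns to the route at 12.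

Step 4 (second use of the relay). The risks are those of step 2, plus acid-induced reorganisation of ring A. The fallback is again two separate known reactions: starting from 12, cross-metathesis with 5 alone, isolation of hydroxy enal 13, then the separate bismuth nitrate-mediated acetalisation with 6, returning to the route at 15. This fallback makes no compound outside the list (none F0).

**Further compounds**
F0 | step 2 | none | none
F1 | step 3 | 2-[(2R,4S,6R)-2-methyl-6-pentadecyl-1,3-dioxan-4-yl]ethan-1-ol | CCCCCCCCCCCCCCC[C@@H]1C[C@H](CCO)O[C@H](C)O1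
F0 | step 4 | none | none
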